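**Assumptions.**
- The target has no stereocentres (achiral), so "single enantiomer" is moot. The two sp³ stereocentres in 13 and 14 are transient diastereomeric mixtures and are erased at Step 12.
- The regiochemical calls below are assumptions: para-Cl then ortho-Br on phenol 1; C2-selective carboxylate-directed lithiation of ring B; ArLi attack on the more electrophilic CHO of 12.

## Retrosynthetic overview
1. Target 17 ⇒ global MOM removal ⇒ keto-aldehyde 16. Its ortho-aroyl/CHO pair comes from aerobic (¹O₂) ring-opening of 1-aryl-isobenzofuran 15. This is the proposed new step, a formal oxidative aroylation with a phthalaldehyde.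
2. Isobenzofuran 15 comes from 1,4-elimination of lactol pivalate 14. Lactol 13 comes from the aryllithium of ring A adding to the more electrophilic CHO of phthalaldehyde 12. The five-membered lactol ring forms here, aromatises to the isobenzofuran in Step 12 and is cleaved in Step 13.
3. Ring B (12) is built from methyl 3,5-dihydroxybenzoate by two carboxylate-directed ortho-lithiations (prenyl, then CH₂O). This gives phthalide 10, which is reduced to the diol and oxidised to the dialdehyde. Ring A is built from 3-methoxy-5-methylphenol by Cl, Br, MOM and C–H lithiation.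

## Route

**Step 1**
Reactants: 1, 3-methoxy-5-methylphenol
Product: 2, 4-chloro-3-methoxy-5-methylphenol
Conditions: SO₂Cl₂ (1.0 equiv), cat. AlCl₃, cat. Ph₂S, CH₂Cl₂, 0 °C → rt
Reagents that add atoms: SO₂Cl₂ (O=S(=O)(Cl)Cl)
Why: Sulfide/AlCl₃-modulated SO₂Cl₂ chlorination is strongly para-selective for 3,5-disubstituted phenols (electrophilic aromatic substitution). It puts Cl para to OH, between OMe and Me. No stereocentre.

**Step 2**
Reactants: 2
Product: 3, 2-bromo-4-chloro-5-methoxy-3-methylphenol
Conditions: NBS (1.0 equiv), cat. i-Pr₂NH, CH₂Cl₂, −78 °C → rt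
Reagents that add atoms: NBS (O=C1CCC(=O)N1Br)
Why: Amine-mediated ortho-bromination of phenols. The only activated ortho site that is para to OMe and flanked by Me is C6, so Br goes there. No stereocentre.

**Step 3**
Reactants: 3
Product: 4, 2-bromo-4-chloro-5-methoxy-1-(methoxymethoxy)-3-methylbenzene
Conditions: MOMCl, i-Pr₂NEt, CH₂Cl₂, 0 °C → rt
Reagents that add atoms: MOMCl (COCCl)
Why: Standard phenol O-MOM protection. It leaves a single aromatic C–H (C6), flanked by OMOM and OMe.

**Step 4**
Reactants: 5, methyl 3,5-dihydroxybenzoate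
Product: 6, methyl 3,5-bis(methoxymethoxy)benzoate
Conditions: MOMCl (2.5 equiv), i-Pr₂NEt, CH₂Cl₂, 0 °C → rt
Reagents that add atoms: MOMCl (COCCl)
Why: Bis-O-MOM protection, which gives ring-B ethers that also act as ortho-lithiation directing groups and are removable without touching the ring-A OMe.

**Step 5**
Reactants: 6
Product: 7, 3,5-bis(methoxymethoxy)benzoic acid
Conditions: LiOH, THF/MeOH/H₂O, rt; then aq. NaH₂PO₄ to pH 4
Reagents that add atoms: LiOH/H₂O ([Li+].[OH-])
Why: Saponification; MOM ethers are base-stable.

**Step 6**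
Reactants: 7; 8, prenyl bromide (1-bromo-3-methylbut-2-ene)
Product: 9, 2-(3-methylbut-2-en-1-yl)-3,5-bis(methoxymethoxy)benzoic acid
Conditions: s-BuLi (2.3 equiv), TMEDA, THF, −78 °C, 1 h; then CuI (10 mol %), 8, −78 °C → rt
Reagents that add atoms: 8 (CC(C)=CCBr), used as a numbered reactant
Why: Carboxylate/OMOM cooperative directed ortho-metalation at C2, then Cu-catalysed SN2 prenylation. No stereocentre.

**Step 7**
Reactants: 9
Product: 10, 4,6-bis(methoxymethoxy)-7-(3-methylbut-2-en-1-yl)isobenzofuran-1(3H)-one (phthalide)
Conditions: s-BuLi (2.3 equiv), TMEDA, THF, −78 °C; then monomeric CH₂O (cracked paraformaldehyde); then NaH₂PO₄ workup; then EDC·HCl, DMAP, CH₂Cl₂, rt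
Reagents that add atoms: formaldehyde (C=O)
Why: The second directed ortho-lithiation (C6) is trapped by CH₂O, and the hydroxy-acid then lactonises.

**Step 8**
Reactants: 10
Product: 11, (4,6-bis(methoxymethoxy)-3-(3-methylbut-2-en-1-yl)-1,2-phenylene)dimethanol
Conditions: LiAlH₄, THF, 0 °C
Reagents that add atoms: none (hydride only)
Why: Lactone reduction to the diol. MOM ethers and the alkene are untouched.

**Step 9**
Reactants: 11
Product: 12, 4,6-bis(methoxymethoxy)-3-(3-methylbut-2-en-1-yl)phthalaldehyde
Conditions: (COCl)₂, DMSO, Et₃N, CH₂Cl₂, −78 °C → 0 °C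
Reagents that add atoms: none
Why: Swern oxidation of both benzylic alcohols. This avoids lactol and lactone by-products, which MnO₂ tends to give.

**Step 10**
Reactants: 4; 12
Product: 13, 3-(3-bromo-5-chloro-6-methoxy-2-(methoxymethoxy)-4-methylphenyl)-5,7-bis(methoxymethoxy)-4-(3-methylbut-2-en-1-yl)-1,3-dihydroisobenzofuran-1-ol (lactol, diastereomer mixture)
Conditions: LiTMP (1.2 equiv), THF, −78 °C, 1 h; then add 12 (0.9 equiv, THF), −78 → −20 °C; aq. NH₄Cl
Reagents that add atoms: none (H from workup)
Why: Non-nucleophilic LiTMP metalates the only C–H, which sits between OMOM and OMe and is acidified by the meta halogens; Br/Li exchange is avoided. The aryllithium adds to the more electrophilic C1-CHO, which is meta to both ring-B oxygens (C2-CHO is donor-deactivated). The alkoxide closes onto the neighbouring CHO as a lactol alkoxide, which prevents a second addition. Two transient stereocentres form as a mixture.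

**Step 11**
Reactants: 13
Product: 14, the C1-pivalate of 13 (3-aryl-1-pivaloyloxy-5,7-bis(MOMO)-4-prenyl-1,3-dihydroisobenzofuran, mixture of diastereomers)
Conditions: PivCl, pyridine, DMAP, CH₂Cl₂, rt
Reagents that add atoms: pivaloyl chloride (CC(C)(C)C(=O)Cl)
Why: Acylation of the lactol gives a non-enolisable leaving group that survives strong base.

**Step 12**
Reactants: 14
Product: 15, 1-aryl-isobenzofuran (transient, used in situ; aryl = 3-bromo-5-chloro-6-methoxy-2-(methoxymethoxy)-4-methylphenyl)
Conditions: LiTMP (1.1 equiv), THF, Ar, −78 → −30 °C, 30 min, then cool to −78 °C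
Reagents that add atoms: none (LiOPiv and TMP-H are by-products)
Why: Rickborn-type base-induced 1,4-elimination across the benzo ring (C1–H removed, OPiv expelled) gives the o-quinoid isobenzofuran. Both stereocentres are destroyed.

**Step 13**
Reactants: 15
Product: 16, 2-(3-bromo-5-chloro-6-methoxy-2-(methoxymethoxy)-4-methylbenzoyl)-4,6-bis(methoxymethoxy)-3-(3-methylbut-2-en-1-yl)benzaldehyde
Conditions: O₂ (1 atm), TPP (1 mol %), visible light, THF, −78 °C → rt; then Me₂S
Reagents that add atoms: O₂ (O=O)
Why: Photooxygenation of the isobenzofuran.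
Proposed new method: The isobenzofuran 15 undergoes a very fast [4+2] with ¹O₂ at C1/C3 to give a bridged endoperoxide. Fragmentation, with O-atom transfer to a second isobenzofuran or Me₂S, cleaves the ring O–C bonds to give the o-aroyl benzaldehyde (net 2 × 15 + O₂ → 2 × 16). The closest known reaction is 1,3-diarylisobenzofuran + ¹O₂ → 1,2-diaroylbenzene. The novelty is the telescoped "phthalaldehyde + arene → 2-aroylbenzaldehyde" sequence (Steps 10–13) on a hindered, densely oxygenated, prenylated system. The prenyl alkene reacts with ¹O₂ far more slowly than the isobenzofuran.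

**Step 14**
Reactants: 16
Product: 17, Pestalone G
Conditions: 2 M HCl, MeOH/THF (1:1), 40 °C
Reagents that add atoms: none
Why: Acidolysis of the three aryl MOM ethers (ring-A OMe, aryl halides, CHO and prenyl survive under these mild conditions). This gives the two ring-B OH groups and the ring-A OH chelated to the ketone.

## Compound list
1 | 3-methoxy-5-methylphenol | COc1cc(C)cc(O)c1 | starting material
2 | 4-chloro-3-methoxy-5-methylphenol | COc1cc(O)cc(C)c1Cl | intermediate
3 | 2-bromo-4-chloro-5-methoxy-3-methylphenol | COc1cc(O)c(Br)c(C)c1Cl | intermediate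
4 | 2-bromo-4-chloro-5-methoxy-1-(methoxymethoxy)-3-methylbenzene | COCOc1cc(OC)c(Cl)c(C)c1Br | intermediate
5 | methyl 3,5-dihydroxybenzoate | COC(=O)c1cc(O)cc(O)c1 | starting material
6 | methyl 3,5-bis(methoxymethoxy)benzoate | COC(=O)c1cc(OCOC)cc(OCOC)c1 | intermediate
7 | 3,5-bis(methoxymethoxy)benzoic acid | OC(=O)c1cc(OCOC)cc(OCOC)c1 | intermediate
8 | prenyl bromide | CC(C)=CCBr | starting material
9 | 2-prenyl-3,5-bis(methoxymethoxy)benzoic acid | OC(=O)c1c(CC=C(C)C)c(OCOC)cc(OCOC)c1 | intermediate
10 | 4,6-bis(MOMO)-7-prenylphthalide | O=C1OCc2c1c(CC=C(C)C)c(OCOC)cc2OCOC | intermediate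
11 | (4,6-bis(MOMO)-3-prenyl-1,2-phenylene)dimethanol | OCc1c(CO)c(OCOC)cc(OCOC)c1CC=C(C)C | intermediate
12 | 4,6-bis(MOMO)-3-prenylphthalaldehyde | O=Cc1c(C=O)c(OCOC)cc(OCOC)c1CC=C(C)C | intermediate
13 | lactol (mixture of diastereomers) | OC1OC(c2c(OCOC)c(Br)c(C)c(Cl)c2OC)c2c1c(OCOC)cc(OCOC)c2CC=C(C)C | intermediate
14 | lactol pivalate (mixture of diastereomers) | CC(C)(C)C(=O)OC1OC(c2c(OCOC)c(Br)c(C)c(Cl)c2OC)c2c1c(OCOC)cc(OCOC)c2CC=C(C)C | intermediate
15 | 1-aryl-isobenzofuran (transient) | o1cc2c(OCOC)cc(OCOC)c(CC=C(C)C)c2c1-c1c(OCOC)c(Br)c(C)c(Cl)c1OC | intermediate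
16 | tris-MOM keto-aldehyde | O=Cc1c(OCOC)cc(OCOC)c(CC=C(C)C)c1C(=O)c1c(OCOC)c(Br)c(C)c(Cl)c1OC | intermediate
17 | Pestalone G | COc1c(Cl)c(C)c(Br)c(O)c1C(=O)c1c(C=O)c(O)cc(O)c1CC=C(C)C | target

**Total step count:** 14 (convergent: ring A in 3 steps, ring B in 6 steps, then 5 coupling and finishing steps).
**Longest linear sequence:** 11 steps (5 → 6 → 7 → 9 → 10 → 11 → 12 → 13 → 14 → 15 → 16 → 17, counting Steps 4–14).

## Three steps most likely to fail
1. **Steps 12–13, the proposed new isobenzofuran generation and ¹O₂ ring-opening.** The isobenzofuran may not form, or may be lost to ene or decomposition pathways.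
   Fallback (known chemistry): add the aryllithium from 4 to phthalide 10 (−78 → 0 °C) to give the lactol/hydroxy-ketone, then oxidise the primary alcohol with Dess–Martin periodinane to give 16 directly.
2. **Step 10, hindered aryllithium addition and regioselectivity between the two CHO groups.** Chelation by OMOM could send ArLi to the wrong aldehyde.
   Fallback: open phthalide 10 with AlMe₃/MeNHOMe to the Weinreb amide with a free CH₂OH and protect it as TBS. Add the aryllithium from 4 (regio-defined), remove TBS with TBAF, and oxidise with Dess–Martin periodinane to give 16.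
3. **Steps 1–2, regiochemistry of the Cl and Br installation.** The para-Cl or ortho-Br selectivity may be poor.
   Fallback: start from orcinol. Monochlorinate with SO₂Cl₂ (the two OH groups are equivalent), then mono-O-methylate the more acidic OH ortho to Cl (K₂CO₃, 1 equiv MeI). Brominate with NBS and separate isomers to reach 3.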